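**Strategy**

The synthesis rests on building ring A, the benzoate ring, onto the phenol oxygen of a finished ring B. In ring A the ester-bearing carbon C1 and the oxygen-bearing carbon C6 are adjacent, so both are supplied by the alkyne carbons of a methyl propiolate bound through its β-carbon to the ring B oxygen. One [4+2] benzannulation with the silyl ketene acetal diene of methyl 3-methylbut-2-enoate forms C1–C2 and C5–C6, closes ring A and, after loss of methanol and silicon, sets the C2 phenol, the C4 methyl group and the diaryl ether together. The precursor is this aryloxy ynoate, with ring B protected as 4-methoxybenzyl and silyl ethers.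

Key step: step 9

Remark: ring B is taken from 2-hydroxy-4-methoxybenzaldehyde, because only this isomer leaves the methoxy group para to the phenol oxygen made in the Dakin step (the 5-methoxy isomer would leave it meta and give a regioisomer of ring B); the ring B phenol is carried as a 4-methoxybenzyl ether so that acid can release it after the palmitate is in place, which avoids a hydrogenolysis beside the benzylic ester and an acylation beside a free ring B phenol.

Numbering and abbreviations: ring A: C1 (CO2Me), C2 (OH), C4 (CH3), C6 (O to ring B); ring B: C1 (O to ring A), C2 (CH2O), C4 (OCH3), C6 (OH). PMB = 4-methoxybenzyl; TBS = tert-butyldimethylsilyl; ArB = 2-[(tert-butyldimethylsilyloxy)methyl]-4-methoxy-6-[(4-methoxybenzyl)oxy]phenyl.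

**Route**

Step 1
Reactants: 1 2-hydroxy-4-methoxybenzaldehyde
Product: 2 4-methoxy-2-[(4-methoxybenzyl)oxy]benzaldehyde
Conditions: PMBCl, K2CO3, KI (cat.), DMF, 60 °C
Reagents that add atoms: 4-methoxybenzyl chloride, COc1ccc(CCl)cc1
Why: Williamson etherification, in which K2CO3 deprotonates the chelated phenol and the phenoxide displaces chloride from the benzylic halide while the aldehyde is inert.

Step 2
Reactants: 2 4-methoxy-2-[(4-methoxybenzyl)oxy]benzaldehyde
Product: 4 4-methoxy-2-[(4-methoxybenzyl)oxy]phenol, via aryl formate 3 (not isolated)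
Conditions: mCPBA, CH2Cl2, 0 °C to rt; then K2CO3 (cat.), MeOH, rt
Reagents that add atoms: 3-chloroperoxybenzoic acid, OOC(=O)c1cccc(Cl)c1
Why: Dakin-type oxidation in its Baeyer–Villiger form, in which the electron-rich 2,4-dialkoxyaryl group migrates to give formate 3 and catalytic methanolysis cleaves it, so the new phenol oxygen ends para to the methoxy group and ortho to the PMB ether.

Step 3
Reactants: 4 4-methoxy-2-[(4-methoxybenzyl)oxy]phenol
Product: 5 2-hydroxy-5-methoxy-3-[(4-methoxybenzyl)oxy]benzaldehyde
Conditions: MgCl2, Et3N, (CH2O)n, THF, reflux; dilute HCl work-up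
Reagents that add atoms: paraformaldehyde (as formaldehyde), C=O
Why: Magnesium-mediated ortho-formylation (Casnati–Skattebøl reaction), in which the magnesium phenoxide directs formaldehyde to the only free ortho position and a second equivalent of formaldehyde accepts hydride, so the future ring B CH2O carbon is placed without regioisomers.

Step 4
Reactants: 5 2-hydroxy-5-methoxy-3-[(4-methoxybenzyl)oxy]benzaldehyde
Product: 6 2-(hydroxymethyl)-4-methoxy-6-[(4-methoxybenzyl)oxy]phenol
Conditions: NaBH4, THF/MeOH, 0 °C
Reagents that add atoms: none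
Why: Chemoselective borohydride reduction of the aryl aldehyde at low temperature, which leaves the ethers untouched and avoids the heat or acid that could turn the ortho-hydroxybenzyl alcohol into a quinone methide.

Step 5
Reactants: 6 2-(hydroxymethyl)-4-methoxy-6-[(4-methoxybenzyl)oxy]phenol
Product: 7 2-[(tert-butyldimethylsilyloxy)methyl]-4-methoxy-6-[(4-methoxybenzyl)oxy]phenol
Conditions: TBSCl (1.05 equiv), imidazole, CH2Cl2, 0 °C
Reagents that add atoms: tert-butyldimethylsilyl chloride, CC(C)(C)[Si](C)(C)Cl
Why: Imidazole-mediated silylation is far faster at the unhindered primary alcohol than at the hydrogen-bonded phenol flanked by two ortho substituents, so one equivalent of TBSCl should give the mono-silyl ether.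

Step 6
Reactants: 7 ArB–OH (phenol of step 5); 8 trichloroethylene
Product: 10 (E)-1,2-dichloroethenyl 2-[(tert-butyldimethylsilyloxy)methyl]-4-methoxy-6-[(4-methoxybenzyl)oxy]phenyl ether, via dichloroacetylene 9 (not isolated)
Conditions: K2CO3, DMF, 70 °C
Reagents that add atoms: none
Why: Elimination–addition, in which K2CO3 converts trichloroethylene into dichloroacetylene 9 and the phenoxide adds to it in anti fashion, the standard preparation of aryl (E)-1,2-dichlorovinyl ethers; carbonate leaves the silyl and PMB ethers alone.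

Step 7
Reactants: 10 (E)-1,2-dichloroethenyl ArB ether
Product: 13 methyl 3-{2-[(tert-butyldimethylsilyloxy)methyl]-4-methoxy-6-[(4-methoxybenzyl)oxy]phenoxy}prop-2-ynoate, via chloroethynyl aryl ether 11 (not isolated), via lithium aryloxyacetylide 12 (not isolated)
Conditions: n-BuLi (2.2 equiv), THF, −78 to −40 °C; then ClCO2Me, −78 to 0 °C; anhydrous work-up
Reagents that add atoms: methyl chloroformate, COC(Cl)=O
Why: Dehydrochlorination of 10 by n-BuLi gives chloroalkyne 11, chlorine–lithium exchange with the second equivalent gives acetylide 12, and C-acylation by the chloroformate gives the ynoate, the established dichlorovinyl ether route to substituted ynol ethers, run cold so that ring lithiation and benzylic deprotonation do not compete.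

Step 8
Reactants: 14 methyl 3-methylbut-2-enoate
Product: 16 (1Z)-1-methoxy-3-methyl-1-(trimethylsilyloxy)buta-1,3-diene, via lithium dienolate 15 (not isolated)
Conditions: LiN(iPr)2, THF, −78 °C; then TMSCl, −78 °C to rt; filtration and distillation under N2
Reagents that add atoms: chlorotrimethylsilane, C[Si](C)(C)Cl
Why: γ-Deprotonation of the senecioate by the lithium amide gives the extended dienolate 15, which is silylated on oxygen to the vinylogous silyl ketene acetal; the geometry shown is the one expected from the s-cis ester and is of no consequence later, because C1 of the diene becomes an aromatic carbon.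

Step 9
Reactants: 13 methyl 3-(ArB-oxy)prop-2-ynoate; 16 (1Z)-1-methoxy-3-methyl-1-(trimethylsilyloxy)buta-1,3-diene
Product: 19 methyl 2-hydroxy-4-methyl-6-{2-[(tert-butyldimethylsilyloxy)methyl]-4-methoxy-6-[(4-methoxybenzyl)oxy]phenoxy}benzoate, via cyclohexadiene cycloadduct 17 (not isolated), via aryl trimethylsilyl ether 18 (not isolated)
Conditions: 16 (2.5 equiv), PhMe, 110 °C, sealed tube; then 0.1 M HCl (aq), THF, 0 °C
Reagents that add atoms: none
Why: The electron-rich vinylogous ketene acetal 16 bonds through its CH2 terminus (diene C4) to the ether-bearing β-carbon of ynoate 13 and through its acetal carbon to the ester-bearing α-carbon, in a concerted but asynchronous normal-demand Diels–Alder reaction (or its stepwise Michael/ring-closure limit), to give cyclohexa-1,4-diene 17. The closest known reaction type is the cycloaddition–aromatisation of 1-alkoxy-1-silyloxybuta-1,3-dienes with acetylenic esters, which delivers salicylates. Ring A closes as a six-membered carbocycle by intermolecular [4+2] cycloaddition that forms C5–C6 and C1–C2; thermal 1,4-elimination of methanol from the acetal carbon and C5 then aromatises it to silyl ether 18, and dilute acid frees the C2 phenol. No stereocentre remains, since the acetal carbon of 17 is a transient racemic centre that becomes aromatic C2. The step needs one regiochemistry, ester carbon beside the acetal carbon, and the polarisation of both partners secures it: the ester keeps the β-carbon of 13 electrophilic despite the aryloxy donor, and the two oxygens at diene C1 make diene C4 the nucleophilic terminus. The PMB, silyl and aryl ethers are inert to heat in toluene, and the excess of diene offsets the lowered reactivity of the donor-substituted ynoate and the diene consumed by the liberated methanol.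

Step 10
Reactants: 19 methyl 2-hydroxy-4-methyl-6-(ArB-oxy)benzoate
Product: 20 methyl 2-hydroxy-6-{2-(hydroxymethyl)-4-methoxy-6-[(4-methoxybenzyl)oxy]phenoxy}-4-methylbenzoate
Conditions: Bu4NF, AcOH, THF, 0 °C to rt
Reagents that add atoms: none
Why: Fluoride-mediated cleavage of the primary silyl ether, with acetic acid buffering to keep the benzylic alkoxide and the salicylate phenoxide protonated so that the neighbouring methyl ester is not attacked.

Step 11
Reactants: 20 benzylic alcohol of step 10; 21 palmitoyl chloride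
Product: 22 methyl 2-{2-[(hexadecanoyloxy)methyl]-4-methoxy-6-[(4-methoxybenzyl)oxy]phenoxy}-6-hydroxy-4-methylbenzoate
Conditions: pyridine, CH2Cl2, 0 °C (1.1 equiv of 21)
Reagents that add atoms: none
Why: Acylation of the primary benzylic alcohol by the acid chloride with pyridine; the only other hydroxyl is the salicylate phenol, which is hydrogen-bonded to its ester and should not react with one equivalent at 0 °C.

Step 12
Reactants: 22 PMB-protected palmitate of step 11
Product: 23 betaethrin E, methyl 2-{2-[(hexadecanoyloxy)methyl]-6-hydroxy-4-methoxyphenoxy}-6-hydroxy-4-methylbenzoate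
Conditions: TFA (5% v/v), Et3SiH, CH2Cl2, 0 °C
Reagents that add atoms: none
Why: Acidolysis of the aryl PMB ether, in which dilute TFA ionises the benzylic C–O bond and triethylsilane reduces the 4-methoxybenzyl cation before it can alkylate ring B, while the methyl ester, the palmitate (its benzylic carbon has no strong ortho or para donor) and the diaryl ether should be stable.

**Compound list**

1 | 2-hydroxy-4-methoxybenzaldehyde | O=Cc1ccc(OC)cc1O | starting material
2 | 4-methoxy-2-[(4-methoxybenzyl)oxy]benzaldehyde | O=Cc1ccc(OC)cc1OCc1ccc(OC)cc1 | intermediate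
3 | 4-methoxy-2-[(4-methoxybenzyl)oxy]phenyl formate | O=COc1ccc(OC)cc1OCc1ccc(OC)cc1 | intermediate
4 | 4-methoxy-2-[(4-methoxybenzyl)oxy]phenol | Oc1ccc(OC)cc1OCc1ccc(OC)cc1 | intermediate
5 | 2-hydroxy-5-methoxy-3-[(4-methoxybenzyl)oxy]benzaldehyde | Oc1c(C=O)cc(OC)cc1OCc1ccc(OC)cc1 | intermediate
6 | 2-(hydroxymethyl)-4-methoxy-6-[(4-methoxybenzyl)oxy]phenol | Oc1c(CO)cc(OC)cc1OCc1ccc(OC)cc1 | intermediate
7 | 2-[(tert-butyldimethylsilyloxy)methyl]-4-methoxy-6-[(4-methoxybenzyl)oxy]phenol | Oc1c(CO[Si](C)(C)C(C)(C)C)cc(OC)cc1OCc1ccc(OC)cc1 | intermediate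
8 | trichloroethylene | ClC=C(Cl)Cl | starting material
9 | dichloroacetylene | ClC#CCl | intermediate
10 | (E)-1,2-dichloroethenyl 2-[(tert-butyldimethylsilyloxy)methyl]-4-methoxy-6-[(4-methoxybenzyl)oxy]phenyl ether | Cl/C=C(Cl)\Oc1c(CO[Si](C)(C)C(C)(C)C)cc(OC)cc1OCc1ccc(OC)cc1 | intermediate
11 | chloroethynyl 2-[(tert-butyldimethylsilyloxy)methyl]-4-methoxy-6-[(4-methoxybenzyl)oxy]phenyl ether | ClC#COc1c(CO[Si](C)(C)C(C)(C)C)cc(OC)cc1OCc1ccc(OC)cc1 | intermediate
12 | lithium {2-[(tert-butyldimethylsilyloxy)methyl]-4-methoxy-6-[(4-methoxybenzyl)oxy]phenoxy}acetylide | [Li]C#COc1c(CO[Si](C)(C)C(C)(C)C)cc(OC)cc1OCc1ccc(OC)cc1 | intermediate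
13 | methyl 3-{2-[(tert-butyldimethylsilyloxy)methyl]-4-methoxy-6-[(4-methoxybenzyl)oxy]phenoxy}prop-2-ynoate | COC(=O)C#COc1c(CO[Si](C)(C)C(C)(C)C)cc(OC)cc1OCc1ccc(OC)cc1 | intermediate
14 | methyl 3-methylbut-2-enoate | COC(=O)C=C(C)C | starting material
15 | lithium (1E)-1-methoxy-3-methylbuta-1,3-dien-1-olate (OLi cis to C3) | CO/C(O[Li])=C/C(C)=C | intermediate
16 | (1Z)-1-methoxy-3-methyl-1-(trimethylsilyloxy)buta-1,3-diene | CO/C(O[Si](C)(C)C)=C/C(C)=C | intermediate
17 | methyl 2-{2-[(tert-butyldimethylsilyloxy)methyl]-4-methoxy-6-[(4-methoxybenzyl)oxy]phenoxy}-6-methoxy-4-methyl-6-(trimethylsilyloxy)cyclohexa-1,4-diene-1-carboxylate (racemic) | COC(=O)C1=C(Oc2c(CO[Si](C)(C)C(C)(C)C)cc(OC)cc2OCc2ccc(OC)cc2)CC(C)=CC1(OC)O[Si](C)(C)C | intermediate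
18 | methyl 2-{2-[(tert-butyldimethylsilyloxy)methyl]-4-methoxy-6-[(4-methoxybenzyl)oxy]phenoxy}-4-methyl-6-(trimethylsilyloxy)benzoate | COC(=O)c1c(O[Si](C)(C)C)cc(C)cc1Oc1c(CO[Si](C)(C)C(C)(C)C)cc(OC)cc1OCc1ccc(OC)cc1 | intermediate
19 | methyl 2-hydroxy-4-methyl-6-{2-[(tert-butyldimethylsilyloxy)methyl]-4-methoxy-6-[(4-methoxybenzyl)oxy]phenoxy}benzoate | COC(=O)c1c(O)cc(C)cc1Oc1c(CO[Si](C)(C)C(C)(C)C)cc(OC)cc1OCc1ccc(OC)cc1 | intermediate
20 | methyl 2-hydroxy-6-{2-(hydroxymethyl)-4-methoxy-6-[(4-methoxybenzyl)oxy]phenoxy}-4-methylbenzoate | COC(=O)c1c(O)cc(C)cc1Oc1c(CO)cc(OC)cc1OCc1ccc(OC)cc1 | intermediate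
21 | palmitoyl chloride | CCCCCCCCCCCCCCCC(=O)Cl | starting material
22 | methyl 2-{2-[(hexadecanoyloxy)methyl]-4-methoxy-6-[(4-methoxybenzyl)oxy]phenoxy}-6-hydroxy-4-methylbenzoate | CCCCCCCCCCCCCCCC(=O)OCc1cc(OC)cc(OCc2ccc(OC)cc2)c1Oc1cc(C)cc(O)c1C(=O)OC | intermediate
23 | betaethrin E, methyl 2-{2-[(hexadecanoyloxy)methyl]-6-hydroxy-4-methoxyphenoxy}-6-hydroxy-4-methylbenzoate | CCCCCCCCCCCCCCCC(=O)OCc1cc(OC)cc(O)c1Oc1cc(C)cc(O)c1C(=O)OC | target

**Step count**

Total steps: 12. Longest linear sequence: 11 steps (steps 1–7 and 9–12); step 8 is a one-step side branch.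

**Steps most likely to fail**

Step 9. The donor-substituted ynoate may react so slowly that the diene is lost to desilylation. The addition may also stop at an open-chain conjugate adduct, or divert to [2+2] addition across the ketene acetal double bond. The fallback forms the diaryl ether by C–O coupling instead of building ring A; it sets out from phenol 7 and comes back at 19. Commercial 2,6-dihydroxy-4-methylbenzoic acid is condensed with acetone (trifluoroacetic anhydride, TFA) to 5-hydroxy-2,2,7-trimethyl-4H-1,3-benzodioxin-4-one F1. Triflation (Tf2O, pyridine, CH2Cl2, 0 °C) gives 2,2,7-trimethyl-4-oxo-4H-1,3-benzodioxin-5-yl trifluoromethanesulfonate F2. Buchwald–Hartwig C–O coupling of F2 with 7 (Pd(OAc)2, 2-(di-tert-butylphosphino)-2',4',6'-triisopropylbiphenyl, K3PO4, toluene, 100 °C) should give 5-{2-[(tert-butyldimethylsilyloxy)methyl]-4-methoxy-6-[(4-methoxybenzyl)oxy]phenoxy}-2,2,7-trimethyl-4H-1,3-benzodioxin-4-one F3. Methanolysis of the dioxinone (K2CO3, MeOH, rt) then returns to 19.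

Step 7. Ring lithiation or benzylic deprotonation by n-BuLi may compete with acetylide formation, and the push–pull ynoate may be hydrated or oligomerised during isolation. The fallback avoids organolithium chemistry; it sets out from phenol 7 and comes back at 13. Methyl prop-2-ynoate is brominated (N-bromosuccinimide, AgNO3 cat., acetone) to methyl 3-bromoprop-2-ynoate F4. Conjugate addition of 7 (K2CO3, acetone, 0 °C) should give methyl (2E)-3-bromo-3-{2-[(tert-butyldimethylsilyloxy)methyl]-4-methoxy-6-[(4-methoxybenzyl)oxy]phenoxy}prop-2-enoate F5. Dehydrobromination with LiN(SiMe3)2 (THF, −78 °C) then gives 13.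

Step 12. The 4-methoxybenzyl cation may re-alkylate the electron-rich ring B, or the acid may ionise the benzylic ester. The fallback changes the order of events; it sets out from 19 and comes back at target 23. Hydrogenolysis of the PMB ether (H2, Pd/C, EtOAc) gives methyl 2-{2-[(tert-butyldimethylsilyloxy)methyl]-6-hydroxy-4-methoxyphenoxy}-6-hydroxy-4-methylbenzoate F6. Desilylation (Bu4NF, AcOH, THF) gives methyl 2-hydroxy-6-[2-hydroxy-6-(hydroxymethyl)-4-methoxyphenoxy]-4-methylbenzoate F7. Lipase-catalysed transesterification with vinyl palmitate (immobilised Candida antarctica lipase B, tert-butyl methyl ether, 40 °C), which acylates aliphatic primary alcohols in preference to phenols, then gives 23.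

**Further compounds**

F1 | step 9 | 5-hydroxy-2,2,7-trimethyl-4H-1,3-benzodioxin-4-one | Cc1cc(O)c2c(c1)OC(C)(C)OC2=O
F2 | step 9 | 2,2,7-trimethyl-4-oxo-4H-1,3-benzodioxin-5-yl trifluoromethanesulfonate | Cc1cc(OS(=O)(=O)C(F)(F)F)c2c(c1)OC(C)(C)OC2=O
F3 | step 9 | 5-{2-[(tert-butyldimethylsilyloxy)methyl]-4-methoxy-6-[(4-methoxybenzyl)oxy]phenoxy}-2,2,7-trimethyl-4H-1,3-benzodioxin-4-one | Cc1cc(Oc3c(CO[Si](C)(C)C(C)(C)C)cc(OC)cc3OCc3ccc(OC)cc3)c2c(c1)OC(C)(C)OC2=O
F4 | step 7 | methyl 3-bromoprop-2-ynoate | COC(=O)C#CBr
F5 | step 7 | methyl (2E)-3-bromo-3-{2-[(tert-butyldimethylsilyloxy)methyl]-4-methoxy-6-[(4-methoxybenzyl)oxy]phenoxy}prop-2-enoate | COC(=O)/C=C(/Br)Oc1c(CO[Si](C)(C)C(C)(C)C)cc(OC)cc1OCc1ccc(OC)cc1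
F6 | step 12 | methyl 2-{2-[(tert-butyldimethylsilyloxy)methyl]-6-hydroxy-4-methoxyphenoxy}-6-hydroxy-4-methylbenzoate | COC(=O)c1c(O)cc(C)cc1Oc1c(CO[Si](C)(C)C(C)(C)C)cc(OC)cc1O
F7 | step 12 | methyl 2-hydroxy-6-[2-hydroxy-6-(hydroxymethyl)-4-methoxyphenoxy]-4-methylbenzoate | COC(=O)c1c(O)cc(C)cc1Oc1c(CO)cc(OC)cc1O
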